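# Proposed synthesis of 2-(4-hydroxybenzyl)-3-[2-(2-hydroxyphenyl)ethyl]-5-methoxyphenol (13)

Atom labels used throughout: ring A is C1 (OMe), C2 (H), C3 (OH), C4 (bearing C7 and ring B), C5 (bearing the bridge C8–C9 to ring C), C6 (H). Ring B is the 4-hydroxyphenyl ring and ring C the 2-hydroxyphenyl ring. Compound numbers are those of the steps and the compound list.

## The problem

The target 13 is three benzene rings joined only by saturated carbon links. Ring A carries the methylene C7 to ring B at C4 and the ethylene bridge C8–C9 to ring C at C5. No ring is fused and there is no stereocentre, so the difficulty is purely regiochemical. Ring A is 1,2,3,5-tetrasubstituted, with three neighbouring groups (C3–O, C4–C7, C5–C8) and C4 wedged between two ortho substituents. Electrophilic substitution of a resorcinol monomethyl ether cannot tell C2, C4 and C6 apart, so the pattern must come from directed chemistry. Four oxygen atoms must end up differentiated, one as a methyl ether and three as free phenols. The methyl ether is therefore best bought in place and the phenols released together at the end. Once C7 is a benzylic alcohol ortho to the C3 hydroxyl and para to the C1 methoxy group it ionises easily to an ortho-quinone methide, so such intermediates must be kept from acid and heat, and the benzyl ethers chosen as protecting groups exclude any early hydrogenation. The enabling feature is that, with C7 carried as a carboxyl carbon on C4, ring A is a para-anisic acid whose ortho positions are C5 (already alkylated) and C3 (still C–H). A carboxylate-bound palladium can then reach only C3–H, and the directing carbon later becomes the benzylic methylene.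

## Retrosynthesis

**13 from 12.** The C7–O bond of the carbinol and the two benzyl ether C–O bonds are cut together by hydrogenolysis. Separate deoxygenation and deprotection would cost a step and expose a quinone-methide-prone system to acid. With one reduction, the free phenols exist only in the last flask. The forward reaction must cleave three benzylic C–O bonds without touching the arenes.

**12 from 9 and 11.** The C7–ring B bond is cut to the salicylaldehyde 9 and the aryl Grignard reagent 11, made from bromide 10. The neighbouring options are conjugate addition of an arylboron nucleophile to the quinone methide of 8, or Friedel–Crafts benzylation of a phenol by 8. The first would save one step, but it passes through an unsubstituted quinone methide that oligomerises and rests on thinner precedent. The second gives ortho/para mixtures. The carbon–magnesium bond fixes the position on ring B, and addition to an aldehyde tolerates the two ortho substituents around C7. Precursor 9 is simpler by a whole ring. The forward step must be a 1,2-addition to an aldehyde that carries a magnesium phenoxide.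

**9 from 8 from 7.** No skeletal bond is cut here; C7 is stepped from carboxyl to hydroxymethyl to formyl. A free salicylic acid cannot be stopped at the aldehyde by hydride, so full reduction with LiAlH4 followed by benzylic oxidation with MnO2 is preferred. The reagents must leave the phenol, the benzyl ether and the activated benzylic C–O bond of 8 intact.

**7 from 6 (key disconnection).** The C3–O bond is cut. Starting from a more highly oxygenated benzoic acid would reintroduce the problem of telling oxygens apart. Directed ortho-lithiation of an amide would compete with lateral lithiation at C8. Cutting C3–O leaves acid 6, whose ring A has a 1,2,4-pattern available from a purchasable bromide. The forward reaction must oxygenate C3–H selectively in the presence of the benzylic C8–H bonds, ring C and the benzyl ether.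

**6 from 5 from 3 and 4.** After ester hydrolysis, the C5–C8 bond is cut to aryl bromide 3 and alkylborane 4 (B-alkyl Suzuki–Miyaura coupling). A Sonogashira or Heck coupling would form the same bond but require a later alkene or alkyne reduction that spares the benzyl ether. The borane delivers the saturated bridge directly. The ester is used because a free carboxylate could interfere with transmetalation.

**4 from 2 from 1.** The C8–B bond is traced to anti-Markovnikov hydroboration of styrene 2, and the C8=C9 bond to Wittig methylenation of aldehyde 1. Both are routine and leave the benzyl ether untouched.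

## Roads not taken

**Alternative 1:** The cut is the C9–ring C bond, with the ring C oxygen tied temporarily to C8, so that the bridge and the ring C phenol are stored as the 2-arylbenzofuran A1. Forward, the ring A alkyne A2 and 2-iodophenol A3 undergo Sonogashira coupling (PdCl2(PPh3)2, CuI, Et3N), and the phenol oxygen then adds to the alkyne to give A1. A final hydrogenation must saturate the furan C8=C9 bond, cleave the then benzylic C8–O bond and remove two benzyl ethers.
- Merits: the coupling–cyclisation is among the most dependable palladium reactions, A3 needs no protecting group, and one reduction would do four jobs.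
- Weak points: A2 already contains the full C3-oxygen/C4-benzyl/C5-carbon array, so the regiochemical problem is only moved into its preparation. The alkyne also sits beside a bulky ortho benzyl group. Reductive opening of a benzofuran is much less routine than debenzylation, and forcing conditions put three benzene rings at risk.
- Comparison: as a single step, formation of A1 is more certain than a C–H hydroxylation, and here this road is better. The chosen plan sets against it that its key step creates the ring A pattern from a purchasable arene, that its bridge is saturated from the start, and that its last step only breaks benzylic C–O bonds.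

**Alternative 2:** The cut goes through ring A itself (C4–C5 and C2–C3), which is assembled from the benzylmalonate A5 and the enone A6. NaOMe in methanol adds the malonate anion to the β-carbon of A6, and the methyl ketone enolate of the adduct closes onto one ester to give the cyclohexane-1,3-dione A4. Its diastereomers are of no consequence.
- Merits: all carbons of ring A, C7 and the bridge are in place after one step from two simple fragments. No transition metal and no C–H activation are involved, and the carbon substituents are placed by construction.
- Weak points: the Michael donor is a fully substituted carbon, so the addition builds a quaternary centre next to a tertiary one and is reversible. The Claisen closure must attack a hindered ester. A4 is still three operations from an arene: loss of the ester carbon, dehydrogenation, and a methylation that must select the C1 oxygen over the C3 oxygen of an unsymmetrical dione on a modest steric bias.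
- Comparison: this road is cheaper in reagents, probably better on scale, and free of the uncertainty of a site-selective oxidation. The chosen plan sets against it that the methyl ether is bought in its place, that a directing group fixes the hydroxyl position, and that no aromatisation is needed.

**Alternative 3:** The cut removes both ring–bridge bonds at once (C5–C8 and C9–ring C). The vinylboronic ester A9 and the ring C aryllithium A10 form a boron ate complex. Pd(OAc)2 with a MandyPhos-type bisphosphine couples it with the ring A triflate A8 through a 1,2-metallate shift of the aryl group from boron to C9, giving the secondary benzylic boronate A7.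
- Merits: three components meet in one mild step, and the method is well documented for aryl triflates.
- Weak points: A7 carries a C–B bond and a stereocentre at C9 that the target lacks, so a protodeboronation must follow and a costly chiral ligand serves a centre that is erased. A8 is an ortho-substituted, hindered electrophile. As in alternative 1, A8 presupposes the whole ring A pattern.
- Comparison: this is the most convergent of the four roads, a real advantage over the linear chosen plan. The chosen plan sets against it a bridge made in one pot with no superfluous functional group to remove, and a ring A whose pattern is created and not assumed.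

Key step: step 4

Remarks on the chemistry: compounds 1, 3 and 10 are taken as purchasable. Carbinol 12 is formed as a racemate, and its only stereocentre is removed in step 8.

## Route

Step 1
Reactants: 1 2-(benzyloxy)benzaldehyde
Product: 2 1-(benzyloxy)-2-ethenylbenzene
Conditions: Ph3PCH3Br, KOtBu, THF, 0 °C to rt
Reagents that add atoms: methyltriphenylphosphonium bromide, C[P+](c1ccccc1)(c1ccccc1)c1ccccc1.[Br-]
Why: Wittig methylenation of an aromatic aldehyde with the unstabilised ylide is routine; the benzyl ether is inert to the base and a terminal alkene raises no geometry question.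

Step 2
Reactants: 2 1-(benzyloxy)-2-ethenylbenzene; 3 methyl 2-bromo-4-methoxybenzoate
Product: 5 methyl 2-{2-[2-(benzyloxy)phenyl]ethyl}-4-methoxybenzoate, via 9-{2-[2-(benzyloxy)phenyl]ethyl}-9-borabicyclo[3.3.1]nonane 4 (not isolated)
Conditions: 9-BBN-H, THF, 0 °C to rt; then 3, PdCl2(dppf) (5 mol %), aq. K3PO4, DMF, 60 °C
Reagents that add atoms: none
Why: 9-BBN-H hydroborates styrenes with high anti-Markovnikov selectivity, placing boron on the terminal carbon C8, and the B-alkyl Suzuki–Miyaura coupling then forms C5–C8; the ortho ester speeds oxidative addition, the wide-bite-angle ligand favours reductive elimination over β-hydride elimination, and any partial ester hydrolysis is harmless because step 3 saponifies.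

Step 3
Reactants: 5 methyl 2-{2-[2-(benzyloxy)phenyl]ethyl}-4-methoxybenzoate
Product: 6 2-{2-[2-(benzyloxy)phenyl]ethyl}-4-methoxybenzoic acid
Conditions: LiOH·H2O, THF/MeOH/H2O, 60 °C; then aq. HCl
Reagents that add atoms: lithium hydroxide, [Li+].[OH-]
Why: Saponification of a methyl benzoate with one ortho substituent is straightforward; both ethers are inert, and acidification frees the carboxylic acid needed as the directing group.

Step 4
Reactants: 6 2-{2-[2-(benzyloxy)phenyl]ethyl}-4-methoxybenzoic acid
Product: 7 2-{2-[2-(benzyloxy)phenyl]ethyl}-6-hydroxy-4-methoxybenzoic acid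
Conditions: Pd(OAc)2 (10 mol %), KOAc (2 equiv), benzoquinone (1 equiv), O2 (1 atm), DMA, 115 °C; then aq. HCl
Reagents that add atoms: dioxygen, O=O
Why: The potassium carboxylate of 6 binds Pd(OAc)2 through oxygen, and acetate-assisted concerted metalation–deprotonation at C3–H gives a five-membered aryl carboxylate chelate of divalent palladium. Dioxygen then oxygenates the aryl–palladium bond, so the new hydroxyl oxygen comes from O2, with benzoquinone assisting turnover, and the C3–O bond is released as the potassium salicylate, which acid work-up converts into 7. The closest known reaction type is the palladium-catalysed, carboxylate-directed ortho C–H hydroxylation of benzoic acids under 1 atm of O2, documented for alkyl- and alkoxy-substituted benzoic acids. No ring is closed and no stereocentre is formed. The selectivity needed is C3–H over the benzylic C8–H bonds, over the C–H bonds of ring C and over the benzyl ether methylene. The substrate secures it because C5 is blocked, so C3 is the only ortho aryl C–H; palladation of an aryl C–H through a five-membered chelate is favoured over the six-membered benzylic palladacycle that would lead to a phthalide; and ring C and the ether lie beyond the reach of the carboxylate. Once C3 is oxygenated both ortho positions are filled, so a second hydroxylation cannot occur.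

Step 5
Reactants: 7 2-{2-[2-(benzyloxy)phenyl]ethyl}-6-hydroxy-4-methoxybenzoic acid
Product: 8 3-{2-[2-(benzyloxy)phenyl]ethyl}-2-(hydroxymethyl)-5-methoxyphenol
Conditions: LiAlH4, THF, 0 °C to rt; aq. potassium sodium tartrate work-up
Reagents that add atoms: none
Why: Hydride reduction of a carboxylic acid by LiAlH4 gives the primary alcohol while the phenol is carried as its aluminate and the benzyl ether is inert; low temperature and a non-acidic work-up should prevent hydrogenolysis of the activated benzylic C–O bond and ionisation to the quinone methide.

Step 6
Reactants: 8 3-{2-[2-(benzyloxy)phenyl]ethyl}-2-(hydroxymethyl)-5-methoxyphenol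
Product: 9 2-{2-[2-(benzyloxy)phenyl]ethyl}-6-hydroxy-4-methoxybenzaldehyde
Conditions: activated MnO2, CH2Cl2, rt
Reagents that add atoms: none
Why: Activated MnO2 oxidises benzylic alcohols selectively under neutral heterogeneous conditions; the salicylaldehyde formed is stabilised by its internal hydrogen bond and should not be oxidised further, and the phenol and benzyl ether are untouched.

Step 7
Reactants: 9 2-{2-[2-(benzyloxy)phenyl]ethyl}-6-hydroxy-4-methoxybenzaldehyde; 10 1-(benzyloxy)-4-bromobenzene
Product: 12 3-{2-[2-(benzyloxy)phenyl]ethyl}-2-{[4-(benzyloxy)phenyl](hydroxy)methyl}-5-methoxyphenol (racemic), via 4-(benzyloxy)phenylmagnesium bromide 11 (not isolated)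
Conditions: Mg, THF, reflux (10 to 11); then 9, 3 equiv of 11, THF, 0 °C to rt; aq. NH4Cl
Reagents that add atoms: none
Why: Grignard formation from an aryl bromide followed by 1,2-addition to an aldehyde; the first equivalent deprotonates the phenol and further reagent adds to C7, forming the C7–ring B bond at the carbon that carried magnesium; the carbinol stereocentre forms without control and is removed in step 8.

Step 8
Reactants: 12 3-{2-[2-(benzyloxy)phenyl]ethyl}-2-{[4-(benzyloxy)phenyl](hydroxy)methyl}-5-methoxyphenol
Product: 13 2-(4-hydroxybenzyl)-3-[2-(2-hydroxyphenyl)ethyl]-5-methoxyphenol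
Conditions: H2 (1 atm), 10% Pd/C, EtOAc/EtOH, AcOH (cat.), rt
Reagents that add atoms: none
Why: Catalytic hydrogenolysis cleaves both benzyl ethers and the doubly benzylic C7–OH bond, which is strongly activated by the ortho hydroxyl and para methoxy group of ring A and the para oxygen of ring B; at 1 atm over Pd/C the benzene rings should remain intact.

## Compound list

1 | 2-(benzyloxy)benzaldehyde | O=Cc1ccccc1OCc1ccccc1 | starting material
2 | 1-(benzyloxy)-2-ethenylbenzene | C=Cc1ccccc1OCc1ccccc1 | intermediate
3 | methyl 2-bromo-4-methoxybenzoate | COC(=O)c1ccc(OC)cc1Br | starting material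
4 | 9-{2-[2-(benzyloxy)phenyl]ethyl}-9-borabicyclo[3.3.1]nonane | C(Cc1ccccc1OCc1ccccc1)B1C2CCCC1CCC2 | intermediate
5 | methyl 2-{2-[2-(benzyloxy)phenyl]ethyl}-4-methoxybenzoate | COC(=O)c1ccc(OC)cc1CCc1ccccc1OCc1ccccc1 | intermediate
6 | 2-{2-[2-(benzyloxy)phenyl]ethyl}-4-methoxybenzoic acid | COc1ccc(C(=O)O)c(CCc2ccccc2OCc2ccccc2)c1 | intermediate
7 | 2-{2-[2-(benzyloxy)phenyl]ethyl}-6-hydroxy-4-methoxybenzoic acid | COc1cc(O)c(C(=O)O)c(CCc2ccccc2OCc2ccccc2)c1 | intermediate
8 | 3-{2-[2-(benzyloxy)phenyl]ethyl}-2-(hydroxymethyl)-5-methoxyphenol | COc1cc(O)c(CO)c(CCc2ccccc2OCc2ccccc2)c1 | intermediate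
9 | 2-{2-[2-(benzyloxy)phenyl]ethyl}-6-hydroxy-4-methoxybenzaldehyde | COc1cc(O)c(C=O)c(CCc2ccccc2OCc2ccccc2)c1 | intermediate
10 | 1-(benzyloxy)-4-bromobenzene | Brc1ccc(OCc2ccccc2)cc1 | starting material
11 | 4-(benzyloxy)phenylmagnesium bromide | Br[Mg]c1ccc(OCc2ccccc2)cc1 | intermediate
12 | 3-{2-[2-(benzyloxy)phenyl]ethyl}-2-{[4-(benzyloxy)phenyl](hydroxy)methyl}-5-methoxyphenol (racemic) | COc1cc(O)c(C(O)c2ccc(OCc3ccccc3)cc2)c(CCc2ccccc2OCc2ccccc2)c1 | intermediate
13 | 2-(4-hydroxybenzyl)-3-[2-(2-hydroxyphenyl)ethyl]-5-methoxyphenol | COc1cc(O)c(Cc2ccc(O)cc2)c(CCc2ccccc2O)c1 | target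

## Step count and risks

Total: 8 steps. Longest linear sequence: 8 steps (1 to 13); bromide 3 and bromide 10 enter at steps 2 and 7.

**Step 4 (key step).** Three processes threaten it:
- protodecarboxylation of the product, an electron-rich benzoate with both ortho positions filled, at 115 °C in the presence of palladium, which would lose C7;
- competing palladation at the benzylic C8–H bond with lactonisation to a phthalide;
- catalyst inhibition by the chelating salicylate, or autoxidation at the benzyl ether methylene.

Fallback: set out from ester 5 and use ester-directed iridium-catalysed ortho C–H borylation (B2pin2, [Ir(OMe)(cod)]2, tris[3,5-bis(trifluoromethyl)phenyl]phosphine, octane, 80 °C). This should give methyl 2-{2-[2-(benzyloxy)phenyl]ethyl}-4-methoxy-6-(4,4,5,5-tetramethyl-1,3,2-dioxaborolan-2-yl)benzoate F1. Oxidation with NaBO3·4H2O in aqueous THF should give methyl 2-{2-[2-(benzyloxy)phenyl]ethyl}-6-hydroxy-4-methoxybenzoate F2, and LiAlH4 at 0 °C reduces the ester to 8, where the route is rejoined. This bypasses 6 and 7.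

**Step 2.** Transmetalation of the alkylborane to the hindered ortho-substituted arylpalladium may be slow. That would allow protodeboronation, β-hydride elimination or simple reduction of the bromide to compete. Fallback: Heck coupling of 3 with 2 (Pd(OAc)2, P(o-tol)3, Et3N, DMF, 100 °C) to methyl 2-{(E)-2-[2-(benzyloxy)phenyl]ethenyl}-4-methoxybenzoate F3. Diimide reduction of the alkene (TsNHNH2, NaOAc, aqueous THF, reflux) spares the benzyl ether and returns to 5.

**Step 5.** The aluminate of the product may eliminate to a quinone methide that takes up hydride, reducing C7 to a methyl group. The salicyl alcohol may also oligomerise by ionisation on work-up or on silica. Fallback: from 7, close the acetonide with acetone, SOCl2 and DMAP in DME to give 5-{2-[2-(benzyloxy)phenyl]ethyl}-7-methoxy-2,2-dimethyl-4H-1,3-benzodioxin-4-one F4. Partial reduction with iBu2AlH in CH2Cl2 at −78 °C gives a hemiacetal that collapses on work-up directly to aldehyde 9. This rejoins the route at 9 and never forms 8.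

**Step 7.** Addition to the electron-rich, doubly ortho-substituted aldehyde may be sluggish once it is a magnesium phenoxide. The product alkoxide may also ionise to a quinone methide, which could take up a second aryl group or dimerise on work-up. Fallback: from 9, benzylate the phenol (BnBr, K2CO3, DMF) to 2-(benzyloxy)-6-{2-[2-(benzyloxy)phenyl]ethyl}-4-methoxybenzaldehyde F5. Addition of 11 then gives [2-(benzyloxy)-6-{2-[2-(benzyloxy)phenyl]ethyl}-4-methoxyphenyl][4-(benzyloxy)phenyl]methanol F6 (racemic), which cannot form a quinone methide. Hydrogenolysis (H2, Pd/C) of its three benzyl ethers and the carbinol C–O bond gives 13.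

**Step 8.** Cleavage of the C7–OH bond may lag behind debenzylation, leaving a triphenolic carbinol that ionises and oligomerises. Fallback: from 12, ionic reduction with Et3SiH and CF3CO2H in CH2Cl2 at −20 °C to 2-[4-(benzyloxy)benzyl]-3-{2-[2-(benzyloxy)phenyl]ethyl}-5-methoxyphenol F7, followed by plain hydrogenolysis of the two benzyl ethers to 13.

## Further compounds

F1 | step 4 | methyl 2-{2-[2-(benzyloxy)phenyl]ethyl}-4-methoxy-6-(4,4,5,5-tetramethyl-1,3,2-dioxaborolan-2-yl)benzoate | COC(=O)c1c(CCc2ccccc2OCc2ccccc2)cc(OC)cc1B1OC(C)(C)C(C)(C)O1
F2 | step 4 | methyl 2-{2-[2-(benzyloxy)phenyl]ethyl}-6-hydroxy-4-methoxybenzoate | COC(=O)c1c(O)cc(OC)cc1CCc1ccccc1OCc1ccccc1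
F3 | step 2 | methyl 2-{(E)-2-[2-(benzyloxy)phenyl]ethenyl}-4-methoxybenzoate | COC(=O)c1ccc(OC)cc1/C=C/c1ccccc1OCc1ccccc1
F4 | step 5 | 5-{2-[2-(benzyloxy)phenyl]ethyl}-7-methoxy-2,2-dimethyl-4H-1,3-benzodioxin-4-one | COc1cc2OC(C)(C)OC(=O)c2c(CCc2ccccc2OCc2ccccc2)c1
F5 | step 7 | 2-(benzyloxy)-6-{2-[2-(benzyloxy)phenyl]ethyl}-4-methoxybenzaldehyde | COc1cc(OCc2ccccc2)c(C=O)c(CCc2ccccc2OCc2ccccc2)c1
F6 | step 7 | [2-(benzyloxy)-6-{2-[2-(benzyloxy)phenyl]ethyl}-4-methoxyphenyl][4-(benzyloxy)phenyl]methanol (racemic) | COc1cc(OCc2ccccc2)c(C(O)c2ccc(OCc3ccccc3)cc2)c(CCc2ccccc2OCc2ccccc2)c1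
F7 | step 8 | 2-[4-(benzyloxy)benzyl]-3-{2-[2-(benzyloxy)phenyl]ethyl}-5-methoxyphenol | COc1cc(O)c(Cc2ccc(OCc3ccccc3)cc2)c(CCc2ccccc2OCc2ccccc2)c1
A1 | alternative 1 | 2-{3-(benzyloxy)-2-[4-(benzyloxy)benzyl]-5-methoxyphenyl}-1-benzofuran | COc1cc(-c2cc3ccccc3o2)c(Cc2ccc(OCc3ccccc3)cc2)c(OCc2ccccc2)c1
A2 | alternative 1 | 1-(benzyloxy)-2-[4-(benzyloxy)benzyl]-3-ethynyl-5-methoxybenzene | COc1cc(OCc2ccccc2)c(Cc2ccc(OCc3ccccc3)cc2)c(C#C)c1
A3 | alternative 1 | 2-iodophenol | Oc1ccccc1I
A4 | alternative 2 | methyl 1-[4-(benzyloxy)benzyl]-6-{2-[2-(benzyloxy)phenyl]ethyl}-2,4-dioxocyclohexane-1-carboxylate (racemic, mixture of diastereomers) | COC(=O)C1(Cc2ccc(OCc3ccccc3)cc2)C(CCc2ccccc2OCc2ccccc2)CC(=O)CC1=O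
A5 | alternative 2 | dimethyl 2-[4-(benzyloxy)benzyl]propanedioate | COC(=O)C(Cc1ccc(OCc2ccccc2)cc1)C(=O)OC
A6 | alternative 2 | (E)-6-[2-(benzyloxy)phenyl]hex-3-en-2-one | CC(=O)/C=C/CCc1ccccc1OCc1ccccc1
A7 | alternative 3 | 2-(2-{3-(benzyloxy)-2-[4-(benzyloxy)benzyl]-5-methoxyphenyl}-1-[2-(benzyloxy)phenyl]ethyl)-4,4,5,5-tetramethyl-1,3,2-dioxaborolane (configuration at C9 immaterial) | COc1cc(CC(B2OC(C)(C)C(C)(C)O2)c2ccccc2OCc2ccccc2)c(Cc2ccc(OCc3ccccc3)cc2)c(OCc2ccccc2)c1
A8 | alternative 3 | 3-(benzyloxy)-2-[4-(benzyloxy)benzyl]-5-methoxyphenyl trifluoromethanesulfonate | COc1cc(OCc2ccccc2)c(Cc2ccc(OCc3ccccc3)cc2)c(OS(=O)(=O)C(F)(F)F)c1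
A9 | alternative 3 | 2-ethenyl-4,4,5,5-tetramethyl-1,3,2-dioxaborolane | C=CB1OC(C)(C)C(C)(C)O1
A10 | alternative 3 | [2-(benzyloxy)phenyl]lithium | [Li]c1ccccc1OCc1ccccc1
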